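**Retrosynthetic overview**
1. Target 14 ⇐ carbinol silyl ether and 1,3-dithiane-masked ketone (12/13); the β,γ-unsaturated ketone is unmasked last under near-neutral conditions.
2. C1–C2 bond and the (S) carbinol centre ⇐ enantioselective, linear-selective reductive (umpolung) allylation of furan-3-carbaldehyde 11 with the C15 allylic carbonate 10 (the new step).
3. C13–C14 bond ⇐ Corey–Seebach alkylation of 2-isobutyl-1,3-dithiane 6 with the allylic bromide 4.
4. Bromide 4 ⇐ SeO2 oxidation of the terminal (E)-methyl of (2E,6E)-farnesol TBS ether; all three E olefins are bought with farnesol.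
5. Rings: no ring of the target is built (the furan comes with 11); the only ring formed is the temporary dithiane (step 4), opened in step 10.

Assumption: the sense of induction of the chiral carbene in step 8 cannot be predicted with certainty; the enantiomer of the precursor that gives the (S) ether is used, as judged from the first run.

**Step 1**
Reactants: 1 (2E,6E)-3,7,11-trimethyldodeca-2,6,10-trien-1-ol ((2E,6E)-farnesol)
Product: 2 tert-butyl(dimethyl){[(2E,6E)-3,7,11-trimethyldodeca-2,6,10-trien-1-yl]oxy}silane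
Conditions: TBSCl, imidazole, DMF, 0 °C → rt
Reagents that add atoms: tert-butyldimethylsilyl chloride, CC(C)(C)[Si](C)(C)Cl
Why: Standard silylation of a primary allylic alcohol (silyl ether protection) that leaves the olefin geometry untouched and makes the C1 oxygen inert to steps 2–5.

**Step 2**
Reactants: 2 tert-butyl(dimethyl){[(2E,6E)-3,7,11-trimethyldodeca-2,6,10-trien-1-yl]oxy}silane
Product: 3 (2E,6E,10E)-12-[(tert-butyldimethylsilyl)oxy]-2,6,10-trimethyldodeca-2,6,10-trien-1-ol
Conditions: SeO2 (0.3 equiv), t-BuOOH (3 equiv), salicylic acid (0.1 equiv), CH2Cl2, 0 °C → rt, stopped at about 70% conversion, 2 recycled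
Reagents that add atoms: selenium dioxide, O=[Se]=O (transfers the oxygen); tert-butyl hydroperoxide, CC(C)(C)OO (terminal oxygen source that regenerates SeO2)
Why: Catalytic SeO2 allylic oxidation (ene reaction then [2,3]-sigmatropic shift) attacks the most electron-rich terminal trisubstituted olefin and selectively hydroxylates its (E)-methyl group, giving the (E)-allylic alcohol.

**Step 3**
Reactants: 3 (2E,6E,10E)-12-[(tert-butyldimethylsilyl)oxy]-2,6,10-trimethyldodeca-2,6,10-trien-1-ol
Product: 4 {[(2E,6E,10E)-12-bromo-3,7,11-trimethyldodeca-2,6,10-trien-1-yl]oxy}(tert-butyl)dimethylsilane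
Conditions: CBr4, PPh3, CH2Cl2, −20 → 0 °C
Reagents that add atoms: carbon tetrabromide, BrC(Br)(Br)Br
Why: Appel bromination under neutral conditions displaces the primary allylic alkoxyphosphonium by SN2 without allylic transposition or loss of E geometry, and the TBS ether survives.

**Step 4**
Reactants: 5 3-methylbutanal (isovaleraldehyde)
Product: 6 2-(2-methylpropyl)-1,3-dithiane
Conditions: HS(CH2)3SH, BF3·OEt2 (10 mol%), CH2Cl2, 0 °C → rt
Reagents that add atoms: propane-1,3-dithiol, SCCCS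
Why: Lewis-acid-catalysed thioacetalisation of an unhindered aldehyde gives the Corey–Seebach acyl-anion precursor.

**Step 5**
Reactants: 6 2-(2-methylpropyl)-1,3-dithiane; 4 {[(2E,6E,10E)-12-bromo-3,7,11-trimethyldodeca-2,6,10-trien-1-yl]oxy}(tert-butyl)dimethylsilane
Product: 8 tert-butyl(dimethyl){[(2E,6E,10E)-3,7,11-trimethyl-12-[2-(2-methylpropyl)-1,3-dithian-2-yl]dodeca-2,6,10-trien-1-yl]oxy}silane, via 2-lithio-2-(2-methylpropyl)-1,3-dithiane 7 (not isolated)
Conditions: n-BuLi, THF, −30 °C, 2 h; then 4, −78 → −20 °C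
Reagents that add atoms: none
Why: Corey–Seebach umpolung alkylation, in which the soft dithianyl anion displaces the primary allylic bromide by SN2 at carbon, forming the C13–C14 bond with the E olefin retained and the ketone already masked.

**Step 6**
Reactants: 8 tert-butyl(dimethyl){[(2E,6E,10E)-3,7,11-trimethyl-12-[2-(2-methylpropyl)-1,3-dithian-2-yl]dodeca-2,6,10-trien-1-yl]oxy}silane
Product: 9 (2E,6E,10E)-3,7,11-trimethyl-12-[2-(2-methylpropyl)-1,3-dithian-2-yl]dodeca-2,6,10-trien-1-ol
Conditions: Bu4NF, THF, 0 °C → rt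
Reagents that add atoms: none
Why: Fluoride-driven desilylation (strong Si–F bond) frees the primary allylic alcohol, and the dithiane and olefins are inert to it.

**Step 7**
Reactants: 9 (2E,6E,10E)-3,7,11-trimethyl-12-[2-(2-methylpropyl)-1,3-dithian-2-yl]dodeca-2,6,10-trien-1-ol
Product: 10 methyl (2E,6E,10E)-3,7,11-trimethyl-12-[2-(2-methylpropyl)-1,3-dithian-2-yl]dodeca-2,6,10-trien-1-yl carbonate
Conditions: ClCO2Me, pyridine, DMAP (cat.), CH2Cl2, 0 °C
Reagents that add atoms: methyl chloroformate, COC(=O)Cl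
Why: Simple O-acylation gives an allylic carbonate that ionises readily with zerovalent palladium and releases its own alkoxide base in step 8.

**Step 8**
Reactants: 10 methyl (2E,6E,10E)-3,7,11-trimethyl-12-[2-(2-methylpropyl)-1,3-dithian-2-yl]dodeca-2,6,10-trien-1-yl carbonate; 11 furan-3-carbaldehyde
Product: 12 {[(1S,3E,7E,11E)-1-(furan-3-yl)-4,8,12-trimethyl-13-[2-(2-methylpropyl)-1,3-dithian-2-yl]trideca-3,7,11-trien-1-yl]oxy}dimethyl(phenyl)silane
Conditions: CuCl (10 mol%), trans-1,3-bis(2-isopropylphenyl)-4,5-diphenylimidazolinium tetrafluoroborate (11 mol%, as the single enantiomer that gives 12), NaOt-Bu (25 mol%), Pd2(dba)3 (2.5 mol%, dba = dibenzylideneacetone), bis[2-(diphenylphosphino)phenyl] ether (6 mol%), PhMe2Si–Bpin (1.5 equiv, added slowly), 11 (1.5 equiv), toluene/THF, 25 °C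
Reagents that add atoms: 2-[dimethyl(phenyl)silyl]-4,4,5,5-tetramethyl-1,3,2-dioxaborolane, C[Si](C)(c1ccccc1)B1OC(C)(C)C(C)(C)O1
Why: Proposed new method: the chiral carbene–Cu–SiMe2Ph species (from the copper alkoxide and the silylboronate) adds across the C=O of 11, a [1,2]-Brook rearrangement converts the α-silyl alkoxide into an α-silyloxy(3-furyl)methylcopper whose configuration is biased by the C2-symmetric carbene, and this carbon nucleophile transmetalates with retention to the π-allylpalladium formed from 10 by zerovalent palladium (loss of CO2 and methoxide, which turns the copper over), so that inner-sphere reductive elimination at the unsubstituted allyl terminus forms the C1–C2 bond as the linear product with the E olefin retained and the (S) centre set by the copper ligand, while the hindered trisubstituted terminus disfavours competing copper SN2′ silylation; the closest known reaction type is the copper-catalysed silylboronate umpolung of aromatic aldehydes merged with palladium-catalysed cross-coupling, which to the best of current knowledge has not been shown as an enantioselective, linear-selective coupling of a furan aldehyde with a trisubstituted polyprenyl carbonate.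

**Step 9**
Reactants: 12 {[(1S,3E,7E,11E)-1-(furan-3-yl)-4,8,12-trimethyl-13-[2-(2-methylpropyl)-1,3-dithian-2-yl]trideca-3,7,11-trien-1-yl]oxy}dimethyl(phenyl)silane
Product: 13 (1S,3E,7E,11E)-1-(furan-3-yl)-4,8,12-trimethyl-13-[2-(2-methylpropyl)-1,3-dithian-2-yl]trideca-3,7,11-trien-1-ol
Conditions: Bu4NF, THF, 0 °C
Reagents that add atoms: none
Why: Fluoride desilylation cleaves only the Si–O bond of the labile dimethylphenylsilyl ether, so the C–O stereocentre is untouched and the dithiane stays in place.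

**Step 10**
Reactants: 13 (1S,3E,7E,11E)-1-(furan-3-yl)-4,8,12-trimethyl-13-[2-(2-methylpropyl)-1,3-dithian-2-yl]trideca-3,7,11-trien-1-ol
Product: 14 (6E,10E,14E,17S)-17-(furan-3-yl)-17-hydroxy-2,6,10,14-tetramethylheptadeca-6,10,14-trien-4-one (CNP0307189.1)
Conditions: MeI (excess), CaCO3, MeCN/H2O (9:1), 45 °C, dark
Reagents that add atoms: water, O
Why: Alkylative thioacetal hydrolysis (S-methylation to a sulfonium, ring opening, capture by water) runs at near-neutral pH buffered by CaCO3, so the β,γ-unsaturated ketone is released without migration into conjugation and the furan, the olefins and the (S) carbinol are not touched.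

**Compound list**
1 | (2E,6E)-3,7,11-trimethyldodeca-2,6,10-trien-1-ol ((2E,6E)-farnesol) | CC(C)=CCC/C(C)=C/CC/C(C)=C/CO | starting material
2 | tert-butyl(dimethyl){[(2E,6E)-3,7,11-trimethyldodeca-2,6,10-trien-1-yl]oxy}silane | CC(C)=CCC/C(C)=C/CC/C(C)=C/CO[Si](C)(C)C(C)(C)C | intermediate
3 | (2E,6E,10E)-12-[(tert-butyldimethylsilyl)oxy]-2,6,10-trimethyldodeca-2,6,10-trien-1-ol | OC/C(C)=C/CC/C(C)=C/CC/C(C)=C/CO[Si](C)(C)C(C)(C)C | intermediate
4 | {[(2E,6E,10E)-12-bromo-3,7,11-trimethyldodeca-2,6,10-trien-1-yl]oxy}(tert-butyl)dimethylsilane | BrC/C(C)=C/CC/C(C)=C/CC/C(C)=C/CO[Si](C)(C)C(C)(C)C | intermediate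
5 | 3-methylbutanal (isovaleraldehyde) | CC(C)CC=O | starting material
6 | 2-(2-methylpropyl)-1,3-dithiane | CC(C)CC1SCCCS1 | intermediate
7 | 2-lithio-2-(2-methylpropyl)-1,3-dithiane | [Li]C1(CC(C)C)SCCCS1 | intermediate (not isolated)
8 | tert-butyl(dimethyl){[(2E,6E,10E)-3,7,11-trimethyl-12-[2-(2-methylpropyl)-1,3-dithian-2-yl]dodeca-2,6,10-trien-1-yl]oxy}silane | CC(C)CC1(C/C(C)=C/CC/C(C)=C/CC/C(C)=C/CO[Si](C)(C)C(C)(C)C)SCCCS1 | intermediate
9 | (2E,6E,10E)-3,7,11-trimethyl-12-[2-(2-methylpropyl)-1,3-dithian-2-yl]dodeca-2,6,10-trien-1-ol | CC(C)CC1(C/C(C)=C/CC/C(C)=C/CC/C(C)=C/CO)SCCCS1 | intermediate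
10 | methyl (2E,6E,10E)-3,7,11-trimethyl-12-[2-(2-methylpropyl)-1,3-dithian-2-yl]dodeca-2,6,10-trien-1-yl carbonate | CC(C)CC1(C/C(C)=C/CC/C(C)=C/CC/C(C)=C/COC(=O)OC)SCCCS1 | intermediate
11 | furan-3-carbaldehyde | O=Cc1ccoc1 | starting material
12 | {[(1S,3E,7E,11E)-1-(furan-3-yl)-4,8,12-trimethyl-13-[2-(2-methylpropyl)-1,3-dithian-2-yl]trideca-3,7,11-trien-1-yl]oxy}dimethyl(phenyl)silane | C/C(=C\CC/C(C)=C/C[C@H](O[Si](C)(C)c1ccccc1)c1ccoc1)CC/C=C(\C)CC1(CC(C)C)SCCCS1 | intermediate
13 | (1S,3E,7E,11E)-1-(furan-3-yl)-4,8,12-trimethyl-13-[2-(2-methylpropyl)-1,3-dithian-2-yl]trideca-3,7,11-trien-1-ol | C/C(=C\CC/C(C)=C/C[C@H](O)c1ccoc1)CC/C=C(\C)CC1(CC(C)C)SCCCS1 | intermediate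
14 | (6E,10E,14E,17S)-17-(furan-3-yl)-17-hydroxy-2,6,10,14-tetramethylheptadeca-6,10,14-trien-4-one | C/C(=C\CC/C(C)=C/C[C@H](O)c1ccoc1)CC/C=C(\C)CC(=O)CC(C)C | target

**Step count**
Total steps: 10. Longest linear sequence: 9 (steps 1, 2, 3, 5, 6, 7, 8, 9, 10, from 1).

**Three steps most likely to fail**

Step 8 (the proposed new coupling; risks are low enantioselectivity, allylsilane formation, or inhibition by the dithiane). The fallback uses known chemistry, sets out from 9 and comes back to the route at 13. Alcohol 9 is converted with MsCl, 2,4,6-collidine and LiCl in DMF at 0 °C into 2-[(2E,6E,10E)-12-chloro-2,6,10-trimethyldodeca-2,6,10-trien-1-yl]-2-(2-methylpropyl)-1,3-dithiane F1. This chloride is added at −78 °C to activated Ba metal (from BaI2 and two equivalents of lithium biphenylide in THF) to give chloro{(2E,6E,10E)-3,7,11-trimethyl-12-[2-(2-methylpropyl)-1,3-dithian-2-yl]dodeca-2,6,10-trien-1-yl}barium F2. The allylbarium reagent adds to 11 at −78 °C through its unsubstituted α carbon with the E olefin retained, giving racemic (3E,7E,11E)-1-(furan-3-yl)-4,8,12-trimethyl-13-[2-(2-methylpropyl)-1,3-dithian-2-yl]trideca-3,7,11-trien-1-ol F3. Activated MnO2 in CH2Cl2 oxidises this furyl carbinol to (3E,7E,11E)-1-(furan-3-yl)-4,8,12-trimethyl-13-[2-(2-methylpropyl)-1,3-dithian-2-yl]trideca-3,7,11-trien-1-one F4. Corey–Bakshi–Shibata reduction with (R)-1-methyl-3,3-diphenyltetrahydro-1H,3H-pyrrolo[1,2-c][1,3,2]oxazaborole (20 mol%) and catecholborane in toluene at −78 °C (furyl as the large group) then gives the (S) alcohol 13.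

Step 2 (SeO2 oxidation; risks are low conversion, over-oxidation to the enal and oxidation at internal allylic positions). The fallback sets out from 2 and comes back at 3. N-Bromosuccinimide in THF/water at 0 °C converts 2, selectively at the terminal olefin, into racemic (6E,10E)-3-bromo-12-[(tert-butyldimethylsilyl)oxy]-2,6,10-trimethyldodeca-6,10-dien-2-ol F5. K2CO3 in methanol closes it to racemic tert-butyl{[(2E,6E)-9-(3,3-dimethyloxiran-2-yl)-3,7-dimethylnona-2,6-dien-1-yl]oxy}dimethylsilane F6. HIO4·2H2O in Et2O/THF at 0 °C cleaves the epoxide to (4E,8E)-10-[(tert-butyldimethylsilyl)oxy]-4,8-dimethyldeca-4,8-dienal F7. An E-selective Wittig reaction with ethyl 2-(triphenylphosphoranylidene)propanoate in CH2Cl2 gives ethyl (2E,6E,10E)-12-[(tert-butyldimethylsilyl)oxy]-2,6,10-trimethyldodeca-2,6,10-trienoate F8. Reduction with i-Bu2AlH in CH2Cl2 at −78 °C returns 3.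

Step 10 (thioacetal hydrolysis; risks are sluggish S-alkylation of the fully substituted dithiane and migration of the β,γ-olefin on prolonged heating). The fallback sets out from 12 and comes back at 14. It changes the endgame to an oxidative thioacetal cleavage carried out while the carbinol is still silylated. 2-Iodoxybenzoic acid in DMSO/water at 25 °C converts 12 into (6E,10E,14E,17S)-17-{[dimethyl(phenyl)silyl]oxy}-17-(furan-3-yl)-2,6,10,14-tetramethylheptadeca-6,10,14-trien-4-one F9. Pyridine-buffered HF·pyridine in THF at 0 °C then removes the silyl group without base and gives 14.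

**Further compounds**
F1 | step 8 | 2-[(2E,6E,10E)-12-chloro-2,6,10-trimethyldodeca-2,6,10-trien-1-yl]-2-(2-methylpropyl)-1,3-dithiane | CC(C)CC1(C/C(C)=C/CC/C(C)=C/CC/C(C)=C/CCl)SCCCS1
F2 | step 8 | chloro{(2E,6E,10E)-3,7,11-trimethyl-12-[2-(2-methylpropyl)-1,3-dithian-2-yl]dodeca-2,6,10-trien-1-yl}barium | CC(C)CC1(C/C(C)=C/CC/C(C)=C/CC/C(C)=C/C[Ba]Cl)SCCCS1
F3 | step 8 | racemic (3E,7E,11E)-1-(furan-3-yl)-4,8,12-trimethyl-13-[2-(2-methylpropyl)-1,3-dithian-2-yl]trideca-3,7,11-trien-1-ol | C/C(=C\CC/C(C)=C/CC(O)c1ccoc1)CC/C=C(\C)CC1(CC(C)C)SCCCS1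
F4 | step 8 | (3E,7E,11E)-1-(furan-3-yl)-4,8,12-trimethyl-13-[2-(2-methylpropyl)-1,3-dithian-2-yl]trideca-3,7,11-trien-1-one | C/C(=C\CC/C(C)=C/CC(=O)c1ccoc1)CC/C=C(\C)CC1(CC(C)C)SCCCS1
F5 | step 2 | racemic (6E,10E)-3-bromo-12-[(tert-butyldimethylsilyl)oxy]-2,6,10-trimethyldodeca-6,10-dien-2-ol | CC(C)(O)C(Br)CC/C(C)=C/CC/C(C)=C/CO[Si](C)(C)C(C)(C)C
F6 | step 2 | racemic tert-butyl{[(2E,6E)-9-(3,3-dimethyloxiran-2-yl)-3,7-dimethylnona-2,6-dien-1-yl]oxy}dimethylsilane | CC1(C)OC1CC/C(C)=C/CC/C(C)=C/CO[Si](C)(C)C(C)(C)C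
F7 | step 2 | (4E,8E)-10-[(tert-butyldimethylsilyl)oxy]-4,8-dimethyldeca-4,8-dienal | O=CCC/C(C)=C/CC/C(C)=C/CO[Si](C)(C)C(C)(C)C
F8 | step 2 | ethyl (2E,6E,10E)-12-[(tert-butyldimethylsilyl)oxy]-2,6,10-trimethyldodeca-2,6,10-trienoate | CCOC(=O)/C(C)=C/CC/C(C)=C/CC/C(C)=C/CO[Si](C)(C)C(C)(C)C
F9 | step 10 | (6E,10E,14E,17S)-17-{[dimethyl(phenyl)silyl]oxy}-17-(furan-3-yl)-2,6,10,14-tetramethylheptadeca-6,10,14-trien-4-one | C/C(=C\CC/C(C)=C/C[C@H](O[Si](C)(C)c1ccccc1)c1ccoc1)CC/C=C(\C)CC(=O)CC(C)C
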